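- The constants we can have before this flask come from the runs, and we turn them into times. In the spring run, the gap between [starting material] and its last reading of 15.3% halves in 0.136 h up to the first reading.
- Between 0.333 h and 1.00 h, the spring gap halves more slowly, in 0.209 h. We carry this as the settling half-time, the time in which the gap to the plateau halves. It is a rough reading, since the gap at 1.00 h is 1.7 percentage points and a reading scatters by 0.5 points.
- Next comes the flat rung: from 2.00 h to 6.00 h, both runs hold [starting material] and [target] level within a few scatters.
- The winter run, at 44 mM, reads 16.3% at 1.00 h against 17.0% in the spring run, so we use the same half-time for the new flask.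

| flask | starting material | remark | time |
|---|---|---|---|
| spring | 28 mM | run made earlier |  |
| winter | 44 mM | run made earlier |  |
| flask | 20 mM |  | 8.0 h |

- spring (time / h: starting material / %, target / %): 0.333: 30.8, 38.0; 1.00: 17.0, 44.3; 2.00: 15.3, 43.4; 3.00: 15.3, 44.5; 4.00: 14.4, 44.4; 5.00: 15.9, 43.7; 6.00: 15.3, 44.1
- winter (time / h: starting material / %, target / %): 1.00: 16.3, 43.4; 2.00: 15.2, 44.1; 3.00: 15.0, 45.2; 4.00: 15.3, 44.6; 5.00: 15.4, 43.5; 6.00: 16.0, 44.2

(scatter of a reading: 0.5 percentage points)

- the reaction counts as stopped when no species that holds the starting material changes by six tenths of a point or more over the second half of the time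

- why nothing more happens at 8.0 h, or that something still does (forward and back rates have come level / all of the starting material has reacted / it is still moving)
- conversion of starting material at 8.0 h
- amount of target at 8.0 h, in percent of the starting material charged

- Our reckoning: 8.0 h is 38.2 settling half-times, so we expect the 20 mM flask on the plateau, with conversion 84.7% and target 44.1%.
- The forecast gives forward and back rates have come level, conversion 84.7% and target 44.2%: “The balance looks like a true equilibrium”.
- The flask gives forward and back rates have come level, conversion 84.7% and target 44.3%.

    starting material ⇌ target (K = 2.90, k = 0.0740 min⁻¹)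
    target ⇌ isomer of the product A (K = 0.100, k = 0.130 min⁻¹)
    isomer of the product A ⇌ isomer of the product B (K = 0.200, k = 0.0610 min⁻¹)
    isomer of the product B ⇌ starting material (k = 0.00220 min⁻¹)
    target ⇌ isomer of the product C (K = 0.790, k = 0.120 min⁻¹)

- Taken by the forward step alone at 0.136 h, starting material into target has a half-life of 0.16 h and target into isomer of the product C one of 0.096 h, both short against 8.0 h, as is our settling half-time of 0.209 h. This flask stands under thermodynamic control: at 80.0 h it still shows conversion 84.7% and target 44.3%, and target stays within 5 points of its answer down to at least 1.0 h.
- The same charge stopped at 3.0 h has had 14.4 settling half-times, so we expect the plateau there too. That flask gives conversion 84.7% and target 44.3%.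

The numbers in the tables were computed with made-up constants.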